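I wanted to know what power of free catalyst Tuesday's starting rate follows, and how much of Friday's substrate stands as target at 29 h, with these flasks before me.

| setting | Tuesday's | Wednesday's | Monday's | Friday's |
|---|---|---|---|---|
| substrate | 0.400 M | 0.400 M | 0.400 M | 1.20 M |
| free catalyst | 0.00400 M | 0.00400 M | 0.00800 M | 0.0120 M |
| target |  | 0.120 M |  |  |
| time |  |  |  | 29 h |

| Tuesday's run: time / h | Tuesday's run: [target] / M | Wednesday's run: time / h | Wednesday's run: [target] / M | Monday's run: time / h | Monday's run: [target] / M |
|---|---|---|---|---|---|
| 1.2 | 0.0097 | 1.2 | 0.1379 | 1.2 | 0.0400 |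
| 1.8 | 0.0156 | 1.8 | 0.1454 | 1.8 | 0.0564 |
| 2.9 | 0.0253 | 2.9 | 0.1608 | 2.9 | 0.0810 |
| 4.6 | 0.0380 | 4.6 | 0.1801 | 4.6 | 0.1078 |
| 7.3 | 0.0526 | 7.3 | 0.2106 | 7.3 | 0.1399 |
| 12 | 0.0778 | 12 | 0.2573 | 12 | 0.1819 |
| 18 | 0.1070 | 18 | 0.3117 | 18 | 0.2201 |
| 29 | 0.1613 | 29 | 0.3921 | 29 | 0.2742 |

(standard deviation of a reading: 0.001 M)

- Overall: substrate -> target, with free catalyst as catalyst.
- Constant volume, constant temperature.
- What is held in complexes is read along with the free species.
- An order is taken over about fifteen percent of the charge, up and down.

1. the exponent of [free catalyst] in the starting rate at the charge of the Tuesday's run (at the point where two percent of the substrate have become target)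
2. target in the Friday's run at 29 h, as a share of the substrate charged

From Tuesday's flask to Monday's, c free catalyst doubled and the first reading went from 0.0097 M to 0.0400 M, which in logarithms is an exponent of 2.04. My doubt was that target making target had swollen those readings, so I needed that path's size first.

Where target makes target from substrate (autocatalysis), the logarithm of c target over c substrate climbs in a straight line. Over Wednesday's last two readings it climbed 0.0652 h⁻¹, and dividing by that flask's substrate plus target, 0.520 M, gave 0.125 M⁻¹ h⁻¹, the self-feeding constant: the hourly climb of that logarithm per unit of substrate plus target. At Tuesday's first reading this path was worth at most 0.486 mM h⁻¹ against a mean rate of 8.08 mM h⁻¹, so the exponent stood. Might surviving catalyst inflate the constant? The same slope read 0.131 M⁻¹ h⁻¹ on Monday's flask and 0.140 M⁻¹ h⁻¹ on Tuesday's, and Wednesday's figure was lower than both, so the doubt stayed open and I went on with Wednesday's figure as a reading that might still be too high.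

On Friday's flask the ratio should rise tenfold every 15.3 h, which over 29 h is a factor of 78.5. What remained was the head start, the ratio at 29 h divided by this growth: 0.158 on Tuesday's flask and 0.509 on Monday's. Extending that power to Friday's catalyst gave 1.01 and a share of 98.8 %. But catalyst fades, perhaps sooner in a richer flask, so I also scaled the head start plainly with catalyst, to 0.473, giving 97.4 %. That large change in head start moved the share by 1.4 percentage points, and I committed to the lower figure.

The forecast said 2 and 96 %, lower than my figure, with a constant of 0.136 and the words “Near-complete conversion is expected, unless saturation at high substrate slows it”.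

The steps behind the flasks were these.

    free catalyst + substrate ⇌ catalyst-substrate complex, settled at all times (1.980 M⁻¹)
    catalyst-substrate complex + free catalyst → target + 2 free catalyst (2423 M⁻¹ h⁻¹)
    substrate + target → 2 target (0.1116 M⁻¹ h⁻¹)
    2 free catalyst → 2 spent catalyst (29.59 M⁻¹ h⁻¹)

The exponent came to 2.0 and Friday's share to 96.8 %, and at equal target made, Monday's rate stood 4.1 times Tuesday's. On Tuesday's flask the ratio of c target to c substrate rises by a factor of 3 between a quarter and half of the charge turned; starting from 16.3 h, my reading of the self-feeding constant, 0.125 M⁻¹ h⁻¹, put the half mark at 38.2 h, and the flask reached it at 36.7 h.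

The numbers in the tables were computed on assumed constants.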